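A stirred, isothermal vessel holds transfer agent, initiator and impurity, and free monomer is fed in for 20 s. The west run is this same flask, followed to 40.0 s.

| flask | free monomer | transfer agent | initiator | impurity | remark | time |
|---|---|---|---|---|---|---|
| west | 0.29 M (fed, over 20 s) | 0.029 M | 2.5 mol% | 0.87 mM | the very flask that is asked about, followed so far; the fed solution adds 0.25 times the starting volume |  |
| flask | 0.29 M (fed, over 20 s) | 0.0290 M | 2.5 mol% | 0.87 mM | the fed solution adds 0.25 times the starting volume | 2.0 min |

west run (percent of the free monomer charged)

| time / s | monomer in chains / % | free monomer / % |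
|---|---|---|
| 10.0 | 0.3 | 48.8 |
| 12.0 | 0 | 58.7 |
| 20.0 | 1.8 | 93.8 |
| 25.0 | 2.1 | 91.4 |
| 30.0 | 3.6 | 87.4 |
| 40.0 | 5.8 | 80.7 |

(standard deviation of a reading: 0.5 percentage points)

- amounts are per litre of the starting volume; all of the dose is in the solution fed
- the average divides the monomer in chains by the number of chains begun, living and dead together
- the earlier runs do not show the number of chains; that part of a forecast is a guess
- percentages count the whole charge, also what has not yet gone in

1. average number of monomer units in a chain (chains begun, living or dead) at 2.0 min
2. part of the free monomer that has reacted at 2.0 min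

At 40.0 s in the west run the feed is over, and free monomer has lost 19.3 % of the charge, yet monomer in chains holds 5.8 %, less. The two amounts seem not to fit, but the loss has a second path beside chain growth. Call chain share, a selectivity, the monomer in chains divided by the free monomer lost; it compares two amounts gathered over the same stretch, and it stays steady only while the ratio of the two rates does. It reads 0.301 at 40.0 s and 0.286 at 30.0 s, both with the scatter of the readings.

After the feed, free monomer falls from 93.8 % to 80.7 % in the west run, a first-order constant of 0.00752 s⁻¹. Carried to 2.0 min, this leaves 44.2 %, so c is 55.8 %. Supposing the share steady, an assumption of this reckoning, monomer in chains reaches 16.8 %. The runs show no count of chains, so this reckoning gives no dp.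

The forecast says dp 4.5 (2 to 9), which it calls “largely a guess”, and c 55 % (47 % to 61 %), slightly below this reckoning.

The flask gives dp 16.5 and c 62.4 %.

    free monomer + initiator → living end + monomer in chains (k = 0.0700 M⁻¹ s⁻¹)
    free monomer + living end → monomer in chains + living end, rate k2*[living end]*[free monomer] (k = 1.70 M⁻¹ s⁻¹)
    living end + transfer agent → dead chain (kL = 0.0830 M⁻¹ s⁻¹)
    free monomer → uncatalysed product (k = 0.00510 s⁻¹)
    2 living end → dead end A (k = 0.270 M⁻¹ s⁻¹)
    initiator + impurity → spent initiator B (k = 270 M⁻¹ s⁻¹)

In this flask monomer in chains stands at 25.3 % against the 16.8 % reckoned, and the chain share is 0.405, above the 0.301 read. The living end has grown from 7.76 × 10⁻⁴ M at 0.333 min to 0.00281 M at 2.00 min. Dividing the growth rate by the uncatalysed rate cancels free monomer and leaves k2 times living end over k4, so this ratio moves with the living end, and at 2.00 min it is 0.936. The neighbour charged with 0.72 M holds 0.00712 M of living end at 2.00 min, so that ratio is 2.37. Its chain share is 0.697, above this flask's, and its dp is 28.7.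

The data were computed for an exercise; scatter was added.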